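Each ring A of the target is a resorcinol-type ring whose biaryl carbon C6 lies between the oxygenated carbons C5 and C7, so the C6–C6'' bond is traced back to the central bond of a 1,4-bis(siloxy)buta-1,3-diyne. In one operation, two pyranonyl ketenes, released by photochemical Wolff rearrangement of an (S)-6-diazoacetyl-2-aryl-2,3-dihydropyran-4-one that already holds ring C and C2, add to the two alkynes; cyclobutenone opening and 6π-closure onto pyranone C5 then complete both rings A, forming C8–C8a, C5–C6, C7–C8 and C4a–C5 in each half. The diazoketone comes from an asymmetric methallylation, an oxalate Claisen cyclisation and diazomethane acylation; one global desilylation finishes the synthesis.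

Key step: step 7

Assumption: the target string carries no descriptor for the C6–C6'' axis, so the axis is treated as configurationally unspecified and any atropisomeric forms of the silylated biaryl 17 are carried on together.

Locants: flavanone numbering (O1, C2, C3, C4, C4a, C5–C8, C8a; doubly primed for the second half); TBS = tert-butyldimethylsilyl, TIPS = triisopropylsilyl, Ipc = isopinocampheyl.

Step 1
Reactants: 1 4-(tert-butyldimethylsilyloxy)benzaldehyde
Product: 2 (S)-1-[4-(tert-butyldimethylsilyloxy)phenyl]-3-methylbut-3-en-1-ol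
Conditions: (−)-Ipc2BOMe, CH2=C(CH3)CH2MgCl, Et2O, −78 °C → rt; then 1, −78 °C; H2NCH2CH2OH, rt
Reagents that add atoms: methallylmagnesium chloride, C=C(C)C[Mg]Cl
Why: Brown asymmetric methallylboration: the reagent made from (+)-α-pinene-derived (−)-Ipc2BOMe transfers the methallyl group to the si face of the aldehyde through a chair-like six-membered (Zimmerman–Traxler) transition state, which sets the carbinol carbon (future C2) as S, and the non-oxidative ethanolamine work-up spares the aryl silyl ether.

Step 2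
Reactants: 2 (S)-1-[4-(tert-butyldimethylsilyloxy)phenyl]-3-methylbut-3-en-1-ol
Product: 3 (S)-4-[4-(tert-butyldimethylsilyloxy)phenyl]-4-hydroxybutan-2-one
Conditions: O3, CH2Cl2, −78 °C; Me2S, −78 °C → rt
Reagents that add atoms: ozone, [O-][O+]=O
Why: Ozonolysis with reductive work-up cleaves the 1,1-disubstituted alkene, which reacts far faster than the silyloxyarene, to the methyl ketone without touching the carbinol stereocentre.

Step 3
Reactants: 3 (S)-4-[4-(tert-butyldimethylsilyloxy)phenyl]-4-hydroxybutan-2-one; 4 diallyl oxalate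
Product: 6 allyl (S)-6-[4-(tert-butyldimethylsilyloxy)phenyl]-4-oxo-5,6-dihydro-4H-pyran-2-carboxylate, via hydroxy diketo ester 5 (not isolated)
Conditions: LiN(SiMe3)2 (3.3 equiv), THF, −78 °C; 4, −78 → 0 °C; 1 M HCl quench; TsOH·H2O (10 mol %), CH2Cl2, rt
Reagents that add atoms: none
Why: Crossed Claisen condensation of the ketol dianion (alkoxide plus kinetic methyl-side enolate) with the oxalate, followed by acid-catalysed hemiketalisation of the 6-hydroxyl onto the C2 ketone and dehydration (the classical oxalate route to 4-oxo-dihydropyran-2-carboxylates), builds ring C without breaking the carbinol C–O bond, so the S configuration is retained.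

Step 4
Reactants: 6 allyl (S)-6-[4-(tert-butyldimethylsilyloxy)phenyl]-4-oxo-5,6-dihydro-4H-pyran-2-carboxylate
Product: 7 (S)-6-[4-(tert-butyldimethylsilyloxy)phenyl]-4-oxo-5,6-dihydro-4H-pyran-2-carboxylic acid
Conditions: Pd(PPh3)4 (3 mol %), PhNHMe, THF, rt
Reagents that add atoms: none
Why: Tsuji–Trost deallylation: zerovalent palladium ionises the allyl ester to a π-allyl complex that N-methylaniline captures, which frees the acid under neutral conditions and so avoids hydroxide, the cause of retro-oxa-Michael racemisation at the aryl-bearing carbon and of aryl silyl ether loss.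

Step 5
Reactants: 7 (S)-6-[4-(tert-butyldimethylsilyloxy)phenyl]-4-oxo-5,6-dihydro-4H-pyran-2-carboxylic acid
Product: 9 (S)-2-[4-(tert-butyldimethylsilyloxy)phenyl]-6-(diazoacetyl)-2,3-dihydro-4H-pyran-4-one, via acid chloride 8 (not isolated)
Conditions: Me2C=C(Cl)NMe2, CH2Cl2, 0 °C → rt; then CH2N2 (4 equiv), Et2O, 0 °C
Reagents that add atoms: diazomethane, C=[N+]=[N-]
Why: Neutral conversion of the acid into its chloride by the α-chloroenamine, then acylation of diazomethane (first stage of the Arndt–Eistert sequence, the excess CH2N2 consuming HCl), which at 0 °C should outrun dipolar addition to the trisubstituted, oxygen-substituted C=C.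

Step 6
Reactants: 10 1,4-bis(trimethylsilyl)buta-1,3-diyne
Product: 13 1,4-bis(triisopropylsilyloxy)buta-1,3-diyne, via dilithiobutadiyne 11 (not isolated), via dilithium diynediolate 12 (not isolated)
Conditions: MeLi·LiBr (2.1 equiv), THF, 0 °C → rt; t-BuOOLi (from t-BuOOH and LiN(SiMe3)2, 2.2 equiv), THF, −78 → 0 °C; TIPSOTf (2.5 equiv), −78 → 0 °C; filtration through Et3N-deactivated silica
Reagents that add atoms: tert-butyl hydroperoxide, CC(C)(C)OO; triisopropylsilyl trifluoromethanesulfonate, CC(C)[Si](OS(=O)(=O)C(F)(F)F)(C(C)C)C(C)C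
Why: Twofold C–Si cleavage by MeLi gives the bis-acetylide, each carbanion attacks the peroxide O–O bond of t-BuOOLi (acetylide-to-ynolate oxidation), and the bulky silyl triflate silylates both ynolates on oxygen, the standard preparation of triisopropylsilyl ynol ethers from lithium acetylides.

Step 7
Reactants: 9 (S)-2-[4-(tert-butyldimethylsilyloxy)phenyl]-6-(diazoacetyl)-2,3-dihydro-4H-pyran-4-one (2.5 equiv); 13 1,4-bis(triisopropylsilyloxy)buta-1,3-diyne
Product: 17 4',4'''-bis-O-(tert-butyldimethylsilyl)-7,7''-bis-O-(triisopropylsilyl)succedaneaflavanone, via pyranonyl ketene 14 (not isolated), via bis(cyclobutenone) 15 (not isolated), via bis(dienylketene) 16 (not isolated)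
Conditions: hν (medium-pressure Hg lamp, Pyrex filter, λ > 300 nm), degassed ClCH2CH2Cl, 20 °C; then 80 °C
Reagents that add atoms: none
Why: Irradiation expels N2 from each molecule of 9 and the Wolff 1,2-shift of the pyranonyl group (making C8–C8a) gives vinylketene 14, whose carbonyl carbon (future C5) bonds to the oxygen-remote, nucleophilic alkyne carbon (future C6) and whose CH (future C8) bonds to the siloxy-bearing carbon (future C7) in a [2+2] cycloaddition at each alkyne of 13, giving the bis(3-siloxy-4-pyranonylcyclobut-2-enone) 15. On warming, each four-membered ring undergoes 4π-electrocyclic opening to dienylketene 16, and each ring A is closed by a thermal 6π-electrocyclisation of the ketene carbon onto pyranone C5 (C4a–C5), after which enolisation of the doubly activated C4a–H delivers the chelated 5-hydroxy phenol. The closest known reaction is the photochemical-Wolff (second-generation) Danheiser benzannulation of α'-diazo enones with siloxyalkynes, run here twice on one conjugated diyne whose central bond becomes C6–C6''. No stereocentre is created: the sp3 carbons of 15 and of the cyclohexadienone are erased on aromatisation, and C2, remote from every bond-forming site and never exposed to base, keeps its S configuration. The selectivity required is regiochemical: the oxygen lone pair polarises each alkyne so that only the internal diyne carbons attack the ketene carbonyl, which places C6 between the new 5-OH and the 7-OSi group, while closure can occur only at C5 of the pyranone, the sole vinylic terminus, which fixes O1 at C8a. Completing both cycloadditions at ambient temperature before heating lets the second ketene meet an alkyne carried by a small cyclobutenone instead of a 2,6-disubstituted arene, and keeps a free ortho-phenol from sitting next to a siloxyalkyne.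

Step 8
Reactants: 17 4',4'''-bis-O-(tert-butyldimethylsilyl)-7,7''-bis-O-(triisopropylsilyl)succedaneaflavanone
Product: 18 succedaneaflavanone
Conditions: HF·pyridine, THF/pyridine, 0 °C → rt
Reagents that add atoms: none
Why: Fluoride cleaves the four aryl Si–O bonds (desilylation) in a mildly acidic medium that keeps the 4'-oxygen protonated and ring C closed, so both C2 centres stay S.

Compound list

1 | 4-(tert-butyldimethylsilyloxy)benzaldehyde | O=Cc1ccc(O[Si](C)(C)C(C)(C)C)cc1 | starting material
2 | (S)-1-[4-(tert-butyldimethylsilyloxy)phenyl]-3-methylbut-3-en-1-ol | C=C(C)C[C@H](O)c1ccc(O[Si](C)(C)C(C)(C)C)cc1 | intermediate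
3 | (S)-4-[4-(tert-butyldimethylsilyloxy)phenyl]-4-hydroxybutan-2-one | CC(=O)C[C@H](O)c1ccc(O[Si](C)(C)C(C)(C)C)cc1 | intermediate
4 | diallyl oxalate | C=CCOC(=O)C(=O)OCC=C | starting material
5 | allyl (S)-6-[4-(tert-butyldimethylsilyloxy)phenyl]-6-hydroxy-2,4-dioxohexanoate (not isolated) | C=CCOC(=O)C(=O)CC(=O)C[C@H](O)c1ccc(O[Si](C)(C)C(C)(C)C)cc1 | intermediate
6 | allyl (S)-6-[4-(tert-butyldimethylsilyloxy)phenyl]-4-oxo-5,6-dihydro-4H-pyran-2-carboxylate | C=CCOC(=O)C1=CC(=O)C[C@@H](c2ccc(O[Si](C)(C)C(C)(C)C)cc2)O1 | intermediate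
7 | (S)-6-[4-(tert-butyldimethylsilyloxy)phenyl]-4-oxo-5,6-dihydro-4H-pyran-2-carboxylic acid | OC(=O)C1=CC(=O)C[C@@H](c2ccc(O[Si](C)(C)C(C)(C)C)cc2)O1 | intermediate
8 | (S)-6-[4-(tert-butyldimethylsilyloxy)phenyl]-4-oxo-5,6-dihydro-4H-pyran-2-carbonyl chloride (not isolated) | ClC(=O)C1=CC(=O)C[C@@H](c2ccc(O[Si](C)(C)C(C)(C)C)cc2)O1 | intermediate
9 | (S)-2-[4-(tert-butyldimethylsilyloxy)phenyl]-6-(diazoacetyl)-2,3-dihydro-4H-pyran-4-one | [N-]=[N+]=CC(=O)C1=CC(=O)C[C@@H](c2ccc(O[Si](C)(C)C(C)(C)C)cc2)O1 | intermediate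
10 | 1,4-bis(trimethylsilyl)buta-1,3-diyne | C[Si](C)(C)C#CC#C[Si](C)(C)C | starting material
11 | 1,4-dilithiobuta-1,3-diyne (not isolated) | [Li]C#CC#C[Li] | intermediate
12 | dilithium buta-1,3-diyne-1,4-diolate (not isolated) | [Li]OC#CC#CO[Li] | intermediate
13 | 1,4-bis(triisopropylsilyloxy)buta-1,3-diyne | CC(C)[Si](OC#CC#CO[Si](C(C)C)(C(C)C)C(C)C)(C(C)C)C(C)C | intermediate
14 | [(S)-2-[4-(tert-butyldimethylsilyloxy)phenyl]-4-oxo-3,4-dihydro-2H-pyran-6-yl]ketene (not isolated) | O=C=CC1=CC(=O)C[C@@H](c2ccc(O[Si](C)(C)C(C)(C)C)cc2)O1 | intermediate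
15 | 2,2'-bi(cyclobut-2-en-1-one) carrying on each ring a 3-triisopropylsilyloxy group and a 4-[(S)-2-[4-(tert-butyldimethylsilyloxy)phenyl]-4-oxo-3,4-dihydro-2H-pyran-6-yl] group, mixture of epimers at the ring C4 carbons (not isolated) | O=C1C(C2=C(O[Si](C(C)C)(C(C)C)C(C)C)C(C3=CC(=O)C[C@@H](c4ccc(O[Si](C)(C)C(C)(C)C)cc4)O3)C2=O)=C(O[Si](C(C)C)(C(C)C)C(C)C)C1C5=CC(=O)C[C@@H](c6ccc(O[Si](C)(C)C(C)(C)C)cc6)O5 | intermediate
16 | 2,3-bis[1-(triisopropylsilyloxy)-2-[(S)-2-[4-(tert-butyldimethylsilyloxy)phenyl]-4-oxo-3,4-dihydro-2H-pyran-6-yl]vinyl]buta-1,3-diene-1,4-dione, the bis(dienylketene) (not isolated) | O=C=C(C(=C=O)C(O[Si](C(C)C)(C(C)C)C(C)C)=CC1=CC(=O)C[C@@H](c2ccc(O[Si](C)(C)C(C)(C)C)cc2)O1)C(O[Si](C(C)C)(C(C)C)C(C)C)=CC3=CC(=O)C[C@@H](c4ccc(O[Si](C)(C)C(C)(C)C)cc4)O3 | intermediate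
17 | 4',4'''-bis-O-(tert-butyldimethylsilyl)-7,7''-bis-O-(triisopropylsilyl)succedaneaflavanone, the (2S,2''S)-6,6''-linked dimer of 5-hydroxy-7-(triisopropylsilyloxy)-2-[4-(tert-butyldimethylsilyloxy)phenyl]chroman-4-one | O=C1C[C@@H](c2ccc(O[Si](C)(C)C(C)(C)C)cc2)Oc2cc(O[Si](C(C)C)(C(C)C)C(C)C)c(-c3c(O[Si](C(C)C)(C(C)C)C(C)C)cc4c(c3O)C(=O)C[C@@H](c3ccc(O[Si](C)(C)C(C)(C)C)cc3)O4)c(O)c21 | intermediate
18 | succedaneaflavanone, (2S,2''S)-6,6''-binaringenin | O=C1C[C@@H](c2ccc(O)cc2)Oc2cc(O)c(-c3c(O)cc4c(c3O)C(=O)C[C@@H](c3ccc(O)cc3)O4)c(O)c21 | target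

Total step count: 8. Longest linear sequence: 7 steps (steps 1–5, 7 and 8); step 6 makes the diyne in a separate one-step branch.

Steps most likely to fail

Step 7. The second annulation may stall for steric reasons. Siloxyalkyne units may also be lost by protonation from the first-formed phenol, by ketene acylation, or by enone–alkyne photocycloaddition. The fallback sets out from 9 and builds each ring A singly before joining the halves by cross-coupling. The ordinary single Danheiser benzannulation of 9 with 1-(triisopropylsilyloxy)-2-(trimethylsilyl)ethyne F1 (from lithium (trimethylsilyl)acetylide, t-BuOOLi and TIPSOTf), under the conditions of step 7, should give (S)-4'-O-(tert-butyldimethylsilyl)-7-O-(triisopropylsilyl)-6-(trimethylsilyl)naringenin F2. ICl in CH2Cl2 at −78 °C then replaces silicon by iodine at C6 (ipso-iododesilylation) to give (S)-4'-O-(tert-butyldimethylsilyl)-6-iodo-7-O-(triisopropylsilyl)naringenin F3. Part of F3 is converted by Miyaura borylation (PdCl2(dppf), B2pin2, KOAc, dioxane, 80 °C) into the C6 pinacol boronate F4. Suzuki–Miyaura coupling of F3 with F4 (Pd(OAc)2, SPhos, anhydrous K3PO4, toluene, 90 °C) forms C6–C6'' and comes back to the route at 17.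

Step 6. The second acetylide oxidation may fail because the ynolate–acetylide dianion aggregates or precipitates, or the bis-ynolate may be silylated on carbon instead of oxygen. The fallback sets out from 10 and functionalises one terminus at a time, so that no dianion is needed. MeLi·LiBr (1.0 equiv) gives the mono-lithiated diyne, which with t-BuOOLi and then TIPSOTf should give 1-(triisopropylsilyloxy)-4-(trimethylsilyl)buta-1,3-diyne F5. A second round of C–Si cleavage by MeLi·LiBr, peroxide oxidation and O-silylation on F5 comes back to the route at 13.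

Step 5. Dipolar cycloaddition of diazomethane to the electron-poor ring C=C may compete with acylation, and HCl may destroy the diazoketone as it forms. The fallback sets out from 7 (through its chloride 8) and never has a free diazoalkane next to the enone. α-Addition of N-isocyanoiminotriphenylphosphorane (Ph3P=N–N≡C) to 8 in CH2Cl2 gives the phosphazine of the α-keto hydrazonoyl chloride F6. Water cleaves the P=N bond to give the α-keto hydrazonoyl chloride F7, and Et3N removes HCl from F7 to come back to the route at 9.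

Further compounds

F1 | step 7 | 1-(triisopropylsilyloxy)-2-(trimethylsilyl)ethyne | C[Si](C)(C)C#CO[Si](C(C)C)(C(C)C)C(C)C
F2 | step 7 | (S)-2-[4-(tert-butyldimethylsilyloxy)phenyl]-5-hydroxy-7-(triisopropylsilyloxy)-6-(trimethylsilyl)chroman-4-one | O=C1C[C@@H](c2ccc(O[Si](C)(C)C(C)(C)C)cc2)Oc2cc(O[Si](C(C)C)(C(C)C)C(C)C)c([Si](C)(C)C)c(O)c21
F3 | step 7 | (S)-2-[4-(tert-butyldimethylsilyloxy)phenyl]-5-hydroxy-6-iodo-7-(triisopropylsilyloxy)chroman-4-one | O=C1C[C@@H](c2ccc(O[Si](C)(C)C(C)(C)C)cc2)Oc2cc(O[Si](C(C)C)(C(C)C)C(C)C)c(I)c(O)c21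
F4 | step 7 | (S)-2-[4-(tert-butyldimethylsilyloxy)phenyl]-5-hydroxy-6-(4,4,5,5-tetramethyl-1,3,2-dioxaborolan-2-yl)-7-(triisopropylsilyloxy)chroman-4-one | O=C1C[C@@H](c2ccc(O[Si](C)(C)C(C)(C)C)cc2)Oc2cc(O[Si](C(C)C)(C(C)C)C(C)C)c(B3OC(C)(C)C(C)(C)O3)c(O)c21
F5 | step 6 | 1-(triisopropylsilyloxy)-4-(trimethylsilyl)buta-1,3-diyne | C[Si](C)(C)C#CC#CO[Si](C(C)C)(C(C)C)C(C)C
F6 | step 5 | (S)-2-[4-(tert-butyldimethylsilyloxy)phenyl]-6-[2-chloro-2-(triphenylphosphoranylidenehydrazono)acetyl]-2,3-dihydro-4H-pyran-4-one | ClC(=NN=P(c1ccccc1)(c1ccccc1)c1ccccc1)C(=O)C1=CC(=O)C[C@@H](c2ccc(O[Si](C)(C)C(C)(C)C)cc2)O1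
F7 | step 5 | (S)-2-[4-(tert-butyldimethylsilyloxy)phenyl]-6-(2-chloro-2-hydrazonoacetyl)-2,3-dihydro-4H-pyran-4-one | NN=C(Cl)C(=O)C1=CC(=O)C[C@@H](c2ccc(O[Si](C)(C)C(C)(C)C)cc2)O1
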